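**Plan**

1. Ring letters: A = catechol ring (two OH, one OAr, one CH2), B = 1,4-phenylene, C = 3-hydroxy-2-aryloxyphenyl, D = 1,2-phenylene; the 17-membered ring runs A–O–B–CH2CH2–C–O–D–CH2CH2–A.
2. Retrosynthetic cuts, in order: the three O–CH3 bonds of a trimethyl ether; the CH2–CH2 bond between rings B and C (through its CH=CH form, back to an open-chain dialdehyde); both CHO back to C≡N; the aryl(D)–CH2 bond of the D–A bridge; the two diaryl ether C–O bonds.
3. Enabling feature: the two carbons joined in the ring closure are benzylic carbons placed para to the ether oxygen on ring B and ortho to the ether oxygen on ring C. As C≡N they activate exactly the two C–F bonds that become the diaryl ethers; as CHO they are the only carbonyl groups of a non-enolisable dialdehyde, so reductive coupling can only join them to each other.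
4. Forward: two SNAr reactions give A–O–B and C–O–D, hydroboration/Suzuki coupling links them through the D–A bridge, DIBAL-H unveils the dialdehyde, reductive carbonyl coupling closes the macrocycle (the only ring made; all four benzene rings are bought), then hydrogenation and demethylation.
5. Stereochemistry: the target has no stereocentre; the E/Z geometry of the intermediate macrocyclic stilbene is erased by hydrogenation.

Key step: step 6

**Route**

Step 1
Reactants: 1 3-hydroxy-4,5-dimethoxybenzaldehyde; 2 4-fluorobenzonitrile
Product: 3 4-(5-formyl-2,3-dimethoxyphenoxy)benzonitrile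
Conditions: K2CO3, DMF, 120 °C
Reagents that add atoms: none
Why: Nucleophilic aromatic substitution (SNAr, addition–elimination), in which the phenoxide of 1 adds at the carbon para to the nitrile of 2 and fluoride leaves, while the aldehyde of 1 has no α-hydrogen and should survive carbonate in DMF.

Step 2
Reactants: 3 4-(5-formyl-2,3-dimethoxyphenoxy)benzonitrile
Product: 4 4-(5-ethenyl-2,3-dimethoxyphenoxy)benzonitrile
Conditions: Ph3PCH3Br, KOtBu, THF, 0 °C to rt
Reagents that add atoms: methyltriphenylphosphonium bromide, C[P+](c1ccccc1)(c1ccccc1)c1ccccc1.[Br-]
Why: Wittig methylenation, in which the non-stabilised ylide reacts with the aryl aldehyde far faster than with the aryl nitrile, so only C=O should be converted into C=CH2.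

Step 3
Reactants: 5 2-bromophenol; 6 2-fluoro-3-methoxybenzonitrile
Product: 7 2-(2-bromophenoxy)-3-methoxybenzonitrile
Conditions: Cs2CO3, DMSO, 120 °C
Reagents that add atoms: none
Why: Nucleophilic aromatic substitution (SNAr), in which the ortho nitrile of 6 stabilises the anionic adduct formed when 2-bromophenoxide attacks the C–F carbon, the unactivated C–Br bond of 5 being inert under these metal-free conditions.

Step 4
Reactants: 4 4-(5-ethenyl-2,3-dimethoxyphenoxy)benzonitrile; 7 2-(2-bromophenoxy)-3-methoxybenzonitrile
Product: 9 2-[2-[2-[3-(4-cyanophenoxy)-4,5-dimethoxyphenyl]ethyl]phenoxy]-3-methoxybenzonitrile, via alkylborane 8 (not isolated)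
Conditions: 9-BBN, THF, 0 °C to rt; then 7, PdCl2(dppf) (5 mol%), aq. K3PO4, DMF, 70 °C
Reagents that add atoms: none
Why: Anti-Markovnikov hydroboration of the styrene with 9-BBN followed by B-alkyl Suzuki–Miyaura coupling at the aryl bromide should give the saturated two-carbon D–A bridge directly, because 9-BBN adds to a terminal alkene much faster than it reduces an aryl nitrile and Pd(0) inserts only into the C–Br bond.

Step 5
Reactants: 9 2-[2-[2-[3-(4-cyanophenoxy)-4,5-dimethoxyphenyl]ethyl]phenoxy]-3-methoxybenzonitrile
Product: 11 2-[2-[2-[3-(4-formylphenoxy)-4,5-dimethoxyphenyl]ethyl]phenoxy]-3-methoxybenzaldehyde, via bis(iminoalane) 10 (not isolated)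
Conditions: DIBAL-H (3 equiv), CH2Cl2, −78 to −40 °C; then 1 M HCl, rt
Reagents that add atoms: water, O
Why: DIBAL-H partial reduction of nitriles, in which one hydride adds to each C≡N, the N-aluminio imine resists further reduction at low temperature and is hydrolysed to the aldehyde on acidic work-up, while aryl methyl ethers and diaryl ethers are inert.

Step 6
Reactants: 11 2-[2-[2-[3-(4-formylphenoxy)-4,5-dimethoxyphenyl]ethyl]phenoxy]-3-methoxybenzaldehyde
Product: 13 macrocyclic stilbene (tri-O-methyl target bearing CH=CH between rings B and C; E/Z mixture), via titanium pinacolate 12 (not isolated)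
Conditions: TiCl4, Zn, pyridine, THF, reflux; 11 added by syringe pump (final concentration about 2 mM); aqueous work-up
Reagents that add atoms: none
Why: Low-valent titanium generated from TiCl4 and Zn transfers one electron to each of the two aryl aldehydes of 11, the two titanium-bound ketyl radicals couple carbon to carbon to give the cyclic titanium pinacolate 12, and at reflux 12 is deoxygenated on titanium (driven by the strong Ti–O bond) to the stilbene 13. The closest known reaction type is the intramolecular McMurry coupling of aromatic dialdehydes to macrocyclic stilbenes (stilbenophanes). The one ring closed is the 17-membered macrocycle, formed end to end by ketyl–ketyl coupling (a macrocyclisation outside the small-ring stereoelectronic rules), with both oxygens held on titanium so that the two chain termini are templated together. No stereocentre persists, since the two carbinol centres of 12 are destroyed on deoxygenation and the E/Z geometry of 13 is erased in step 7. The step needs ring closure to win over intermolecular coupling and needs chemoselectivity for the two formyl groups: the first is secured by slow addition (pseudo-high dilution) and by the bent shape imposed by the ortho-linked ring D and the flexible D–A ethano bridge, the second by the absence of any other reducible group, the aryl ethers, methoxy groups and saturated bridge being inert to low-valent titanium.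

Step 7
Reactants: 13 macrocyclic stilbene (tri-O-methyl target bearing CH=CH between rings B and C; E/Z mixture)
Product: 14 tri-O-methyl ether of the target (saturated 17-membered macrocycle)
Conditions: H2 (1 atm), 10% Pd/C, EtOAc, rt
Reagents that add atoms: none
Why: Heterogeneous catalytic hydrogenation, in which the disubstituted stilbene C=C of either geometry is saturated on Pd/C while the aryl–oxygen bonds, none of which is a benzylic C–O bond, are not hydrogenolysed.

Step 8
Reactants: 14 tri-O-methyl ether of the target (saturated 17-membered macrocycle)
Product: 16 target CNP0290892.0 (tris-phenol macrocycle), via aryl borate 15 (not isolated)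
Conditions: BBr3 (excess), CH2Cl2, −78 °C to rt; then H2O (degassed)
Reagents that add atoms: none
Why: Lewis-acid ether cleavage (BBr3 demethylation), in which boron coordinates each methoxy oxygen and bromide attacks the methyl carbon by SN2, a path open only to the alkyl–oxygen bonds, so the two diaryl ethers should stay intact and hydrolysis of the aryl borates releases the three phenols.

**Compound list**

1 | 3-hydroxy-4,5-dimethoxybenzaldehyde | COc1cc(C=O)cc(O)c1OC | starting material
2 | 4-fluorobenzonitrile | N#Cc1ccc(F)cc1 | starting material
3 | 4-(5-formyl-2,3-dimethoxyphenoxy)benzonitrile | COc1cc(C=O)cc(Oc2ccc(C#N)cc2)c1OC | intermediate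
4 | 4-(5-ethenyl-2,3-dimethoxyphenoxy)benzonitrile | COc1cc(C=C)cc(Oc2ccc(C#N)cc2)c1OC | intermediate
5 | 2-bromophenol | Oc1ccccc1Br | starting material
6 | 2-fluoro-3-methoxybenzonitrile | COc1cccc(C#N)c1F | starting material
7 | 2-(2-bromophenoxy)-3-methoxybenzonitrile | COc1cccc(C#N)c1Oc1ccccc1Br | intermediate
8 | 4-[5-[2-(9-borabicyclo[3.3.1]nonan-9-yl)ethyl]-2,3-dimethoxyphenoxy]benzonitrile (alkylborane, not isolated) | COc1cc(CCB2C3CCCC2CCC3)cc(Oc2ccc(C#N)cc2)c1OC | intermediate
9 | 2-[2-[2-[3-(4-cyanophenoxy)-4,5-dimethoxyphenyl]ethyl]phenoxy]-3-methoxybenzonitrile | COc1cccc(C#N)c1Oc1ccccc1CCc1cc(OC)c(OC)c(Oc2ccc(C#N)cc2)c1 | intermediate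
10 | bis(N-diisobutylaluminio aldimine) of 9 (both C≡N reduced to CH=N–Al(iBu)2; not isolated) | COc1cccc(C=N[Al](CC(C)C)CC(C)C)c1Oc1ccccc1CCc1cc(OC)c(OC)c(Oc2ccc(C=N[Al](CC(C)C)CC(C)C)cc2)c1 | intermediate
11 | 2-[2-[2-[3-(4-formylphenoxy)-4,5-dimethoxyphenyl]ethyl]phenoxy]-3-methoxybenzaldehyde | COc1cccc(C=O)c1Oc1ccccc1CCc1cc(OC)c(OC)c(Oc2ccc(C=O)cc2)c1 | intermediate
12 | titanium-bound macrocyclic 1,2-diolate (pinacolate) between rings B and C, drawn as the dianion; both diastereomers; not isolated | COc1cc2cc(c1OC)Oc1ccc(cc1)C([O-])C([O-])c1cccc(OC)c1Oc1ccccc1CC2 | intermediate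
13 | macrocyclic stilbene: tri-O-methyl target with CH=CH in place of the CH2CH2 bridge between rings B and C (E/Z mixture) | COc1cc2cc(c1OC)Oc1ccc(cc1)C=Cc1cccc(OC)c1Oc1ccccc1CC2 | intermediate
14 | tri-O-methyl ether of the target: 17-membered macrocycle A–O–B–CH2CH2–C–O–D–CH2CH2–A with OMe on both catechol oxygens of ring A and on the ring C oxygen | COc1cc2cc(c1OC)Oc1ccc(cc1)CCc1cccc(OC)c1Oc1ccccc1CC2 | intermediate
15 | boron-bound target: cyclic bromoboronate across the two catechol oxygens of ring A and O–BBr2 on the ring C oxygen (not isolated) | BrB1Oc2cc3cc(c2O1)Oc1ccc(cc1)CCc1cccc(OB(Br)Br)c1Oc1ccccc1CC3 | intermediate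
16 | CNP0290892.0: 17-membered bis(bibenzyl) macrocycle with a catechol on ring A and one phenol on ring C | Oc1cc2cc(c1O)Oc1ccc(cc1)CCc1cccc(O)c1Oc1ccccc1CC2 | target

**Step count and risks**

Total step count: 8. Longest linear sequence: 7 steps (1 → 3 → 4 → 9 → 11 → 13 → 14 → 16); the branch 5 + 6 → 7 joins at step 4.

Steps most likely to fail:

First, step 6. Intermolecular ketyl coupling could outrun ring closure and give oligomers, or the reaction could stop at the pinacol stage without deoxygenation. The fallback sets out from dialdehyde 11. Double Wittig methylenation (Ph3PCH3Br, KOtBu, THF) should give the bis-styrene 1-ethenyl-2-[2-[2-[3-(4-ethenylphenoxy)-4,5-dimethoxyphenyl]ethyl]phenoxy]-3-methoxybenzene F1. Ring-closing metathesis (second-generation Grubbs catalyst, toluene, 80 °C, about 1 mM, ethene swept out) should then close the same bond under reversible conditions that can correct oligomers back to the ring. It comes back to the route at macrocyclic stilbene 13.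

Second, step 3. The SNAr could stall because the fluoride of 6 lies between two substituents and is electronically deactivated by the adjacent methoxy group, while 2-bromophenoxide is a hindered, weak nucleophile. The fallback leaves 5 and 6 aside and reverses the roles under copper catalysis. It sets out from commercial 2-hydroxy-3-methoxybenzonitrile (COc1cccc(C#N)c1O) and commercial 1-bromo-2-iodobenzene (Brc1ccccc1I). Ullmann-type O-arylation (CuI, picolinic acid, K3PO4, DMSO, 90 °C) should couple selectively at the C–I bond and comes back to the route at 7. No compound outside the compound list is made (F0).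

Third, step 4. Transmetalation of the alkylborane and coupling at the ortho-aryloxy-substituted bromide could be slow, so that protodeboronation, β-hydride elimination or slow nitrile reduction by excess borane take over. The fallback sets out from styrene 4 and bromide 7. A Heck reaction (Pd(OAc)2, P(o-tol)3, Et3N, DMF, 100 °C) should give 2-[2-[(E)-2-[3-(4-cyanophenoxy)-4,5-dimethoxyphenyl]ethenyl]phenoxy]-3-methoxybenzonitrile F2. Hydrogenation of the C=C bond (H2, 1 atm, Pd/C, EtOAc, rt, stopped after alkene uptake so that the nitriles are kept) comes back to the route at dinitrile 9.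

**Further compounds**

F1 | step 6 | 1-ethenyl-2-[2-[2-[3-(4-ethenylphenoxy)-4,5-dimethoxyphenyl]ethyl]phenoxy]-3-methoxybenzene | COc1cccc(C=C)c1Oc1ccccc1CCc1cc(OC)c(OC)c(Oc2ccc(C=C)cc2)c1
F0 | step 3 | none | none
F2 | step 4 | 2-[2-[(E)-2-[3-(4-cyanophenoxy)-4,5-dimethoxyphenyl]ethenyl]phenoxy]-3-methoxybenzonitrile | COc1cccc(C#N)c1Oc1ccccc1/C=C/c1cc(OC)c(OC)c(Oc2ccc(C#N)cc2)c1
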